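## Retrosynthetic overview

1. Plakortolide L ⇒ seco methyl ester (1,2-dioxane-3-acetate with free C4–OH) by lactonisation ⇒ acyclic C6 hydroperoxide by 6-exo peroxy-Michael addition to the C2=C3 enoate ⇒ C6=C7 alkene by Markovnikov capture of O2. These three events run as one telescoped operation: 1,2-dioxane ring first, γ-lactone ring second, as in the presumed biosynthesis.
2. The acyclic (E)-4-hydroxy-2-enoate ⇒ tertiary α-hydroxy ester by semi-reduction and two-carbon olefination.
3. The trisubstituted C6=C7 alkene ⇒ cross-metathesis of a methallyl group with 13-phenyltridec-1-ene (from 11-bromoundec-1-ene and a phenethyl Grignard reagent).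
4. C4 and the C4–C5 bond ⇒ catalytic enantioselective carbonyl-ene reaction of methyl pyruvate with isobutylene.
5. Stereochemistry: C4 from the catalyst, C3 relayed from C4 in the ring closure, C6 formed without control (about 1:1) and its epimer separated at the end.

Assumption: the presumed biosynthesis is taken as O2 capture at C6 of an acyclic polyketide, conjugate addition of the C6 hydroperoxide to the C2=C3 enoate (seco-plakortolide) and lactonisation onto the C4 hydroxyl; plakortolide numbering (C1 = lactone carbonyl) is used, and the target is (3S,4S,6S).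

Abbreviations: t-Bu-box = 2,2′-(propane-2,2-diyl)bis[(4S)-4-tert-butyl-4,5-dihydrooxazole]; thd = 2,2,6,6-tetramethylheptane-3,5-dionate; H2IMes = 1,3-dimesitylimidazolidin-2-ylidene.

## Route

Step 1
Reactants: 1 11-bromoundec-1-ene; 2 (2-phenylethyl)magnesium chloride
Product: 3 13-phenyltridec-1-ene
Conditions: Li2CuCl4 (3 mol%), THF, −10 °C → rt
Reagents that add atoms: none
Why: Copper-catalysed sp3–sp3 Grignard cross-coupling (Kochi coupling) of a primary bromide, which leaves the terminal alkene untouched and creates no stereocentre.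

Step 2
Reactants: 4 methyl pyruvate; 5 isobutylene (2-methylpropene)
Product: 6 methyl (S)-2-hydroxy-2,4-dimethylpent-4-enoate
Conditions: [Cu((S,S)-t-Bu-box)](SbF6)2 (10 mol%), 5 (5 equiv), CH2Cl2, sealed tube, 40 °C
Reagents that add atoms: none
Why: Copper–bis(oxazoline)-catalysed enantioselective carbonyl-ene reaction, in which pyruvate chelates the divalent copper centre through both carbonyls, a tert-butyl group shields the re face of the ketone and isobutylene adds to the si face with transfer of an allylic hydrogen, setting C4 as S.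

Step 3
Reactants: 6 methyl (S)-2-hydroxy-2,4-dimethylpent-4-enoate; 3 13-phenyltridec-1-ene
Product: 7 methyl (S,E)-2-hydroxy-2,4-dimethyl-16-phenylhexadec-4-enoate
Conditions: RuCl2(H2IMes)(=CH-C6H4-2-O-i-Pr) (second-generation Hoveyda–Grubbs catalyst, 5 mol%), 6 (3 equiv, excess recovered), PhMe, 60 °C, Ar sparge
Reagents that add atoms: none
Why: Olefin cross-metathesis of the 1,1-disubstituted alkene of 6 with terminal alkene 3 (ethene purged) gives the trisubstituted C6=C7 alkene as an E/Z mixture that needs no separation, because C6 becomes a planar radical in step 5; C4 is untouched.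

Step 4
Reactants: 7 methyl (S,E)-2-hydroxy-2,4-dimethyl-16-phenylhexadec-4-enoate
Product: 9 methyl (2E,4S,6E)-4-hydroxy-4,6-dimethyl-18-phenyloctadeca-2,6-dienoate, via alpha-hydroxy aldehyde 8 (not isolated)
Conditions: i-Bu2AlH (2.3 equiv), CH2Cl2, −78 °C; then Ph3P=CHCO2Me, −78 → 40 °C
Reagents that add atoms: methyl (triphenylphosphoranylidene)acetate, COC(=O)C=P(c1ccccc1)(c1ccccc1)c1ccccc1
Why: Tandem ester semi-reduction/Wittig olefination, in which the aluminium alkoxide of the tertiary hydroxyl chelates the aluminium hemiacetal so that reduction stops at aldehyde 8, which is released on warming and trapped E-selectively by the stabilised ylide; the quaternary C4 cannot epimerise, and any Z enoate lactonises to a butenolide that converges on 13 in step 5.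

Step 5
Reactants: 9 methyl (2E,4S,6E)-4-hydroxy-4,6-dimethyl-18-phenyloctadeca-2,6-dienoate
Product: 13 plakortolide L, via silyl peroxide 10 (not isolated), via hydroperoxide 11 (not isolated), via seco ester 12 (not isolated)
Conditions: Co(thd)2 (10 mol%), Et3SiH (2 equiv), O2 (1 atm), ClCH2CH2Cl, rt; SiO2 plug, solvent switch; then n-Bu4NF, THF, 0 °C → rt; then TsOH·H2O, rt
Reagents that add atoms: dioxygen, O=O
Why: Proposed new method: a telescoped merger of Mukaiyama–Isayama hydroperoxysilylation (cobalt hydride transfers H to C7 of either alkene isomer, the tertiary C6 radical captures O2 and is silylated to 10), fluoride release of peroxide anion 11, 6-exo-trig oxa-Michael closure of the 1,2-dioxane onto the E-enoate through a chair with C4–OH axial and C4–Me equatorial (an axial C4–Me would be 1,3-diaxial to a C6 alkyl group) so that O–C3 and C4–OH end up cis, and lactonisation of seco ester 12 (alkoxide, then acid) to the cis-fused lactone while any trans adduct can revert by retro-Michael reaction and re-enter; C3 is thus relayed from C4, whereas C6 is fixed at the O2-capture step without control (about 1:1 expected) and the (6R)-epimer is removed by chromatography; the closest known reaction types are cobalt-catalysed hydroperoxysilylation followed by intramolecular hydroperoxide conjugate addition to enoates or butenolides, and γ-lactonisation of γ-hydroxy esters.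

## Compound list

1 | 11-bromoundec-1-ene | C=CCCCCCCCCCBr | starting material
2 | (2-phenylethyl)magnesium chloride | Cl[Mg]CCc1ccccc1 | starting material
3 | 13-phenyltridec-1-ene | C=CCCCCCCCCCCCc1ccccc1 | intermediate
4 | methyl pyruvate | COC(=O)C(C)=O | starting material
5 | isobutylene (2-methylpropene) | CC(C)=C | starting material
6 | methyl (S)-2-hydroxy-2,4-dimethylpent-4-enoate | COC(=O)[C@@](C)(O)CC(C)=C | intermediate
7 | methyl (S,E)-2-hydroxy-2,4-dimethyl-16-phenylhexadec-4-enoate (E shown; formed and used as an E/Z mixture at this alkene) | COC(=O)[C@@](C)(O)C/C(C)=C/CCCCCCCCCCCc1ccccc1 | intermediate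
8 | (S,E)-2-hydroxy-2,4-dimethyl-16-phenylhexadec-4-enal (E/Z as for 7) | O=C[C@@](C)(O)C/C(C)=C/CCCCCCCCCCCc1ccccc1 | intermediate
9 | methyl (2E,4S,6E)-4-hydroxy-4,6-dimethyl-18-phenyloctadeca-2,6-dienoate (E/Z mixture at C6=C7 only) | COC(=O)/C=C/[C@@](C)(O)C/C(C)=C/CCCCCCCCCCCc1ccccc1 | intermediate
10 | methyl (2E,4S,6S)-4-hydroxy-4,6-dimethyl-18-phenyl-6-(triethylsilylperoxy)octadec-2-enoate (formed together with its 6R epimer) | C[C@](OO[Si](CC)(CC)CC)(CCCCCCCCCCCCc1ccccc1)C[C@](C)(O)/C=C/C(=O)OC | intermediate
11 | methyl (2E,4S,6S)-6-hydroperoxy-4-hydroxy-4,6-dimethyl-18-phenyloctadec-2-enoate (together with its 6R epimer) | C[C@](OO)(CCCCCCCCCCCCc1ccccc1)C[C@](C)(O)/C=C/C(=O)OC | intermediate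
12 | methyl 2-[(3S,4S,6S)-4-hydroxy-4,6-dimethyl-6-(12-phenyldodecyl)-1,2-dioxan-3-yl]acetate (seco ester; together with its 6R epimer) | C[C@]1(CCCCCCCCCCCCc2ccccc2)C[C@](C)(O)[C@H](CC(=O)OC)OO1 | intermediate
13 | plakortolide L, (3S,4S,6S): cis-fused 1,2-dioxane/γ-lactone, with C4–Me and the C6 12-phenyldodecyl chain on one face and C6–Me and the lactone on the other | C[C@]1(CCCCCCCCCCCCc2ccccc2)C[C@]2(C)OC(=O)C[C@@H]2OO1 | target

## Step count and risks

Total steps: 5. Longest linear sequence: 4 (steps 2, 3, 4, 5 from methyl pyruvate; equally 1, 3, 4, 5 from 11-bromoundec-1-ene).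

**Step 5 (most likely to fail).** The lack of control at C6 is inherent to the radical O2 capture and is handled only by separation. The addressable risks are the cis/trans outcome at C3 in the acyclic ring closure, incomplete lactonisation, and base-induced peroxide fragmentation. Fallback, setting out from 9: E→Z photoisomerisation (350 nm, benzophenone, benzene) with spontaneous lactonisation gives (S,E)-5-methyl-5-(2-methyl-14-phenyltetradec-2-en-1-yl)furan-2(5H)-one F5. Co(thd)2/Et3SiH/O2 then gives the isolated silyl peroxide (S)-5-methyl-5-[(S)-2-methyl-14-phenyl-2-(triethylsilylperoxy)tetradecyl]furan-2(5H)-one F6. n-Bu4NF liberates (S)-5-[(S)-2-hydroperoxy-2-methyl-14-phenyltetradecyl]-5-methylfuran-2(5H)-one F7, which adds to the butenolide, where only cis fusion is geometrically possible. This comes back to the route at 13.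

**Step 3.** The 1,1-disubstituted alkene of 6 sits next to a quaternary carbon and may be sluggish in metathesis. Fallback, setting out from 2 and 4, with the chain placed in the ene partner instead: Li2CuCl4-catalysed coupling of 2 with commercial 1,10-dibromodecane (in excess) gives (12-bromododecyl)benzene F1. A second Li2CuCl4-catalysed coupling with isopropenylmagnesium bromide gives 2-methyl-14-phenyltetradec-1-ene F2. The carbonyl-ene reaction of F2 with 4 under the step 2 catalyst comes back to the route at 7, accompanied by its regioisomer methyl (S)-2-hydroxy-2-methyl-4-methylidene-16-phenylhexadecanoate F3. F3 is carried along because it gives the same C6 radical in step 5.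

**Step 4.** Over-reduction, or poor release and trapping of the hindered, unprotected α-hydroxy aldehyde, are the concerns. Fallback, setting out from 7: LiAlH4 gives (S,E)-2,4-dimethyl-16-phenylhexadec-4-ene-1,2-diol F4. TEMPO/PhI(OAc)2 oxidation of the primary alcohol in the presence of Ph3P=CHCO2Me (oxidation and Wittig olefination in one pot) comes back to the route at 9.

## Further compounds

F1 | step 3 | (12-bromododecyl)benzene | BrCCCCCCCCCCCCc1ccccc1
F2 | step 3 | 2-methyl-14-phenyltetradec-1-ene | C=C(C)CCCCCCCCCCCCc1ccccc1
F3 | step 3 | methyl (S)-2-hydroxy-2-methyl-4-methylidene-16-phenylhexadecanoate | COC(=O)[C@@](C)(O)CC(=C)CCCCCCCCCCCCc1ccccc1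
F4 | step 4 | (S,E)-2,4-dimethyl-16-phenylhexadec-4-ene-1,2-diol | OC[C@@](C)(O)C/C(C)=C/CCCCCCCCCCCc1ccccc1
F5 | step 5 | (S,E)-5-methyl-5-(2-methyl-14-phenyltetradec-2-en-1-yl)furan-2(5H)-one | C[C@]1(C/C(C)=C/CCCCCCCCCCCc2ccccc2)C=CC(=O)O1
F6 | step 5 | (S)-5-methyl-5-[(S)-2-methyl-14-phenyl-2-(triethylsilylperoxy)tetradecyl]furan-2(5H)-one | C[C@](OO[Si](CC)(CC)CC)(CCCCCCCCCCCCc1ccccc1)C[C@]2(C)OC(=O)C=C2
F7 | step 5 | (S)-5-[(S)-2-hydroperoxy-2-methyl-14-phenyltetradecyl]-5-methylfuran-2(5H)-one | C[C@](OO)(CCCCCCCCCCCCc1ccccc1)C[C@]2(C)OC(=O)C=C2
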